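The route rests on disconnecting C4–C4a and C4'–C4a' of the two 2,2-dimethylpyran rings, which traces O1, O1' and the C6–C6' biaryl bond back to a 4,4'-biphenol core (each ring oxygen para to the biaryl bond). A single thermolysis runs two propargyl Claisen/1,5-hydrogen shift/oxa-6π sequences and closes both pyrans. Its precursor is the 4,4'-bis(2-methylbut-3-yn-2-yloxy)biphenyl skeleton already carrying the future C8 and C8' substituents as inert spectators (3-Br, 3'-OMe), made by a chemoselective Suzuki coupling, so each ring offers one free ortho carbon and no statistical late C–H functionalisation is required. Bromide-to-prenyl exchange and O-demethylation complete the synthesis.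

Key step: step 3

Assumption: compounds 1, 2, 4 and 9 are taken as commercial; the target has no stereocentre, so no stereodescriptor is needed.

Step 1
Reactants: 1 2-bromo-4-iodophenol; 2 2-methoxy-4-(4,4,5,5-tetramethyl-1,3,2-dioxaborolan-2-yl)phenol
Product: 3 3-bromo-3'-methoxybiphenyl-4,4'-diol
Conditions: Pd(PPh3)4 (3 mol%), Na2CO3 (3 equiv), 1,4-dioxane/H2O (4:1), 70 °C
Reagents that add atoms: none
Why: Suzuki–Miyaura coupling; zerovalent palladium inserts into the C–I bond of 1 far faster than into its C–Br bond, which the ortho phenoxide deactivates further, so the biaryl bond forms para to both hydroxyls and the bromine survives as the future C8 handle.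

Step 2
Reactants: 3 3-bromo-3'-methoxybiphenyl-4,4'-diol; 4 3-chloro-3-methylbut-1-yne (3 equiv)
Product: 5 3-bromo-3'-methoxy-4,4'-bis(2-methylbut-3-yn-2-yloxy)biphenyl
Conditions: CuCl2·2H2O (5 mol%), DBU (3.2 equiv), MeCN, 0 °C to rt
Reagents that add atoms: none
Why: Copper-catalysed propargylic etherification; the copper acetylide of 4 ionises to an allenylidene-type electrophile that both phenoxides capture at the tertiary carbon, giving tertiary ethers that direct SN2 alkylation cannot deliver, while the aryl bromide and methyl ether are inert.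

Step 3
Reactants: 5 3-bromo-3'-methoxy-4,4'-bis(2-methylbut-3-yn-2-yloxy)biphenyl
Product: 8 8-bromo-8'-methoxy-2,2,2',2'-tetramethyl-2H,2'H-6,6'-bichromene, via ring-B-closed monochromene 6 (not isolated), via ring-A-closed monochromene 7 (not isolated)
Conditions: o-dichlorobenzene (0.05 M), argon, 180 °C
Reagents that add atoms: none
Why: Each aryl 1,1-dimethylpropargyl ether undergoes an aromatic propargyl Claisen [3,3] shift that bonds the alkyne terminus to the free ortho carbon (the future C4–C4a and C4'–C4a' bonds), the 6-allenylcyclohexadienone enolises, a 1,5-hydrogen shift from the phenol OH to the central allene carbon gives an o-quinone methide, and an oxa-6π electrocyclisation re-forms the O–C(CH3)2 bond. The closest known reaction type is the thermal rearrangement of aryl 1,1-dimethylpropargyl ethers to 2,2-dimethyl-2H-chromenes, here run twice in one molecule through the half-rearranged ethers 6 and 7. Each pyran ring closes by a thermally allowed disrotatory 6π electrocyclisation of the 1-oxatriene (O1–C2 and O1'–C2' bond formation) after the sigmatropic step has set the carbon–carbon bond. No stereocentre is created. The only selectivity needed is delivery to the correct ortho carbon: the para positions are occupied by the biaryl bond, one ortho carbon of each ring is blocked by Br or OMe, and a shift onto a substituted ortho carbon gives a dienone that cannot enolise and reverts, so each ring has a single productive outcome. The gem-dimethyl groups accelerate the [3,3] step and the non-acidic medium protects the chromene products.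

Step 4
Reactants: 8 8-bromo-8'-methoxy-2,2,2',2'-tetramethyl-2H,2'H-6,6'-bichromene; 9 prenyl bromide (1-bromo-3-methylbut-2-ene)
Product: 12 8'-methoxy-2,2,2',2'-tetramethyl-8-(3-methylbut-2-en-1-yl)-2H,2'H-6,6'-bichromene, via aryllithium 10 (not isolated), via arylcopper 11 (not isolated)
Conditions: n-BuLi (1.1 equiv), THF, −78 °C; CuBr·SMe2 (1.2 equiv), −78 to −40 °C; 9 (1.5 equiv), −78 to 0 °C
Reagents that add atoms: none
Why: Bromine–lithium exchange at C8 outpaces deprotonation or addition at −78 °C, and the derived arylcopper undergoes allylic substitution on prenyl bromide at the unhindered primary carbon (γ-attack would build a quaternary carbon), a standard copper-mediated aryl prenylation.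

Step 5
Reactants: 12 8'-methoxy-2,2,2',2'-tetramethyl-8-(3-methylbut-2-en-1-yl)-2H,2'H-6,6'-bichromene
Product: 14 2,2,2',2'-tetramethyl-8-(3-methylbut-2-en-1-yl)-2H,2'H-[6,6'-bichromen]-8'-ol (CNP0158232.0), via sodium phenoxide 13 (not isolated)
Conditions: NaSEt (4 equiv), degassed DMF, 120 °C; then AcOH, 0 °C
Reagents that add atoms: none
Why: Nucleophilic O-demethylation by thiolate (SN2 at the methyl carbon); the 8'-OMe is the only ether with an SN2-accessible carbon, the pyran oxygens being bound to tertiary and aryl carbons, the non-acidic medium spares the chromene and prenyl alkenes, and acetic acid then protonates the phenoxide.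

Compound list
1 | 2-bromo-4-iodophenol | Oc1ccc(I)cc1Br | starting material
2 | 2-methoxy-4-(4,4,5,5-tetramethyl-1,3,2-dioxaborolan-2-yl)phenol | COc1cc(ccc1O)B1OC(C)(C)C(C)(C)O1 | starting material
3 | 3-bromo-3'-methoxybiphenyl-4,4'-diol | Oc1ccc(cc1Br)-c1ccc(O)c(OC)c1 | intermediate
4 | 3-chloro-3-methylbut-1-yne | CC(C)(Cl)C#C | starting material
5 | 3-bromo-3'-methoxy-4,4'-bis(2-methylbut-3-yn-2-yloxy)biphenyl | C#CC(C)(C)Oc1ccc(cc1Br)-c1ccc(OC(C)(C)C#C)c(OC)c1 | intermediate
6 | 6-[3-bromo-4-(2-methylbut-3-yn-2-yloxy)phenyl]-8-methoxy-2,2-dimethyl-2H-chromene (ring B pyran closed, not isolated) | C#CC(C)(C)Oc1ccc(cc1Br)-c1cc(OC)c2OC(C)(C)C=Cc2c1 | intermediate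
7 | 8-bromo-6-[3-methoxy-4-(2-methylbut-3-yn-2-yloxy)phenyl]-2,2-dimethyl-2H-chromene (ring A pyran closed, not isolated) | CC1(C)C=Cc2cc(cc(Br)c2O1)-c1ccc(OC(C)(C)C#C)c(OC)c1 | intermediate
8 | 8-bromo-8'-methoxy-2,2,2',2'-tetramethyl-2H,2'H-6,6'-bichromene | CC1(C)C=Cc2cc(cc(Br)c2O1)-c1cc(OC)c2OC(C)(C)C=Cc2c1 | intermediate
9 | prenyl bromide (1-bromo-3-methylbut-2-ene) | CC(C)=CCBr | starting material
10 | (8'-methoxy-2,2,2',2'-tetramethyl-2H,2'H-[6,6'-bichromen]-8-yl)lithium (not isolated) | [Li]c1cc(-c3cc(OC)c4OC(C)(C)C=Cc4c3)cc2C=CC(C)(C)Oc12 | intermediate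
11 | (8'-methoxy-2,2,2',2'-tetramethyl-2H,2'H-[6,6'-bichromen]-8-yl)copper (not isolated) | [Cu]c1cc(-c3cc(OC)c4OC(C)(C)C=Cc4c3)cc2C=CC(C)(C)Oc12 | intermediate
12 | 8'-methoxy-2,2,2',2'-tetramethyl-8-(3-methylbut-2-en-1-yl)-2H,2'H-6,6'-bichromene | CC(C)=CCc1cc(-c2cc(OC)c3c(c2)C=CC(C)(C)O3)cc2c1OC(C)(C)C=C2 | intermediate
13 | sodium 2,2,2',2'-tetramethyl-8-(3-methylbut-2-en-1-yl)-2H,2'H-[6,6'-bichromen]-8'-olate (not isolated) | CC(C)=CCc1cc(-c2cc([O-])c3c(c2)C=CC(C)(C)O3)cc2c1OC(C)(C)C=C2.[Na+] | intermediate
14 | 2,2,2',2'-tetramethyl-8-(3-methylbut-2-en-1-yl)-2H,2'H-[6,6'-bichromen]-8'-ol (CNP0158232.0) | CC(C)=CCc1cc(-c2cc(O)c3c(c2)C=CC(C)(C)O3)cc2c1OC(C)(C)C=C2 | target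

Total step count: 5. Longest linear sequence: 5 steps (from 1 or 2 to 14).

Steps most likely to fail

Step 3. The allenylphenol and o-quinone methide intermediates may oligomerise at the temperature required, or the second cascade may stall at the half-rearranged stage. The fallback sets out from 5 and returns at 8. Treatment of 5 with catalytic Ph3PAuNTf2 in CH2Cl2 at room temperature should effect a gold-catalysed 6-endo-dig intramolecular hydroarylation of both aryl propargyl ethers. This Friedel–Crafts-type closure forms the same C4–C4a and C4'–C4a' bonds at the only free ortho carbons without dienone or quinone methide intermediates. No compound outside the list is made (F0).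

Step 5. Under hot thiolate the prenyl side chain may degrade, by radical thiol–ene addition or by migration of its double bond into conjugation, or the cleavage may be incomplete. The fallback sets out from 8, before the prenyl group is present, and returns at 14; it moves the ether cleavage ahead of prenylation and ends with a fluoride deprotection.
- Thiolate cleavage of 8 (NaSEt, DMF, 120 °C; AcOH) should give 8-bromo-2,2,2',2'-tetramethyl-2H,2'H-[6,6'-bichromen]-8'-ol F1.
- Silylation (TBSCl, imidazole, DMF, rt) should give 8-bromo-8'-(tert-butyldimethylsilyloxy)-2,2,2',2'-tetramethyl-2H,2'H-6,6'-bichromene F2.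
- Bromine–lithium exchange and copper-mediated prenylation as in step 4 should give 8'-(tert-butyldimethylsilyloxy)-2,2,2',2'-tetramethyl-8-(3-methylbut-2-en-1-yl)-2H,2'H-6,6'-bichromene F3.
- TBAF (THF, 0 °C) then releases the phenol 14.

Step 4. The aryllithium may be protonated to the debrominated arene, Wurtz-type homocoupling may compete, or some substitution may leak to the γ-carbon of the allyl unit. The fallback sets out from 8 and returns at 12 with the polarity inverted. A Stille coupling of the aryl bromide with tributyl(3-methylbut-2-en-1-yl)stannane (Pd(PPh3)4, DMF, 100 °C) should deliver the linear prenyl group by reductive elimination at the less hindered allyl terminus. No compound outside the list is made (F0).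

Further compounds
F0 | step 3 | none | none
F1 | step 5 | 8-bromo-2,2,2',2'-tetramethyl-2H,2'H-[6,6'-bichromen]-8'-ol | CC1(C)C=Cc2cc(cc(Br)c2O1)-c1cc(O)c2OC(C)(C)C=Cc2c1
F2 | step 5 | 8-bromo-8'-(tert-butyldimethylsilyloxy)-2,2,2',2'-tetramethyl-2H,2'H-6,6'-bichromene | CC1(C)C=Cc2cc(cc(Br)c2O1)-c1cc(O[Si](C)(C)C(C)(C)C)c2OC(C)(C)C=Cc2c1
F3 | step 5 | 8'-(tert-butyldimethylsilyloxy)-2,2,2',2'-tetramethyl-8-(3-methylbut-2-en-1-yl)-2H,2'H-6,6'-bichromene | CC(C)=CCc1cc(-c2cc(O[Si](C)(C)C(C)(C)C)c3c(c2)C=CC(C)(C)O3)cc2c1OC(C)(C)C=C2
F0 | step 4 | none | none
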